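# Proposed synthesis of (2S)-7,3′,4′-trihydroxy-8,5′-diprenylflavanone (CNP0315050.1)

## Structural features

The target is a flavanone: a benzo ring A fused to a dihydropyranone ring C (O1, C2, C3, C4=O), with an aryl ring B attached at C2. Ring A carries a free 7-OH and a prenyl group at C8, the carbon flanked by O1 and O7; there is no 5-OH. Ring B is a 3′,4′-catechol with a prenyl group at C5′, ortho to the 4′-OH. The only stereocentre is C2 (S, confirmed from the SMILES), a benzylic carbon bearing O1 and lying β to the C4 ketone; no other stereocentre stands next to it. C2 is configurationally fragile: base (and hot acid) open ring C by retro-oxa-Michael reaction to the achiral 2′-hydroxychalcone, so every step after C2 is set must avoid base. The two o-prenylphenol units close to 2,2-dimethylchromans under strong acid, the trisubstituted alkenes rule out hydrogenolysis, peracids and electrophilic halogenation late in the route, and the free catechol is air-sensitive under base. The real difficulty is to set C2 without ever passing through an open chalcone while joining two electron-rich, prenyl-bearing aryl halves, each with its prenyl group at one defined position. The key step exploits the fact that C2 is the β-carbon of the ring C enone in the chromone oxidation level, and that the C2–C1′ bond is the only bond joining ring B to the benzopyranone.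

## Logic of the disconnections

**14 ⇒ 13.** The three phenolic O–H groups (O7, O3′, O4′) are masked as methoxymethyl acetals, i.e. three O–CH2 bonds are cut. Free phenols would interfere with the lithiation, the boron chemistry and the palladium step, and one kind of group allows a single final operation. There is no skeletal gain; the gain is compatibility. The forward cleavage must be non-basic (C2) and mild enough in acid that the o-prenylphenols do not cyclize.

**13 ⇒ 5 + 12 (key disconnection).** The C2–C1′ bond is cut. In one sentence, the route is a catalytic enantioselective 1,4-addition of arylboronic acid 12 to chromone 5. The cut removes the only stereocentre and divides the molecule into two achiral fragments of similar size, each with one prenyl group already in place. The forward step must deliver the aryl group to one face of C2, react at C2=C3 and not at the prenyl alkenes, and protonate the metal enolate before it can expel the O1 aryloxide.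

**12 ⇒ 10 (through 11).** The C–B bond at the ring B carbon that becomes C1′ is cut back to a C–H bond. In the 1,2,3-trisubstituted arene 10 this is the only C–H with no ortho substituent, so a sterically governed C–H borylation needs no halogen and no differentiation of the two catechol oxygens. The forward step must tolerate the trisubstituted alkene and the acetals.

**10 ⇒ 7 (through 8 and 9).** The aryl C–CH2 bond of the ring B prenyl group is cut. The acetal oxygen directs lithiation to the adjacent carbon, and the two ortho positions of the symmetric 7 are equivalent, so no regiochemical question arises. The forward step needs attack at the primary carbon of the prenyl electrophile.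

**7 ⇒ 6.** Two O–CH2 bonds are cut, back to the symmetric commercial diol 6.

**5 ⇒ 4 ⇒ 3.** After removing the O7 acetal, the C8–CH2 bond of the ring A prenyl group is traced back, through a [3,3] shift, to the O7–C(CH3)2 bond of a tertiary allyl ether. The ether oxygen itself delivers the chain to the ortho carbon with allylic transposition, which turns a reverse-prenyl ether into a normal C-prenyl group. The forward step must choose C8 over C6; the higher C7–C8 bond order of the benzopyranone should secure this.

**3 ⇒ 2 ⇒ 1.** The vinyl group is taken back to an ethynyl group and the O7–C bond is cut, giving the commercial chromone 1 and a tertiary propargylic chloride. The forward steps need semi-hydrogenation that leaves C2=C3 untouched and O-alkylation that does not open the pyranone.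

## Other disconnections considered

**Alternative 1:** (the first that comes to mind) Cut O1–C2. Forward: Claisen–Schmidt condensation of acetophenone A2 with aldehyde A3 gives the 2′-hydroxychalcone A1, which is closed by intramolecular oxa-Michael addition. This cyclization is the microscopic reverse of the process that racemizes C2, so under ordinary base or acid it gives racemic material. A plain chalcone such as A1 offers a chiral catalyst no second binding point; the established enantioselective variants need an extra activating ester at C3 that must be installed and later removed. Each half also needs its own carbonyl handle in addition to its prenyl group. The chosen plan is shorter and sets C2 under conditions in which ring opening is not on the pathway.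

**Alternative 2:** Cut O1–C2 in the SN2 sense. Forward: Mitsunobu cyclization of the (R)-β-hydroxy ketone A4, with inversion, to the (2S)-flavanone; A4 would come from a stereocontrolled acetate-type aldol reaction of A2 with A3. The carbinol carbon of A4 is benzylic and para to O4′, so the activated oxyphosphonium intermediate should ionize easily and erode the inversion. A4 should also dehydrate readily to A1. Acetate aldol reactions are poorly stereocontrolled without an auxiliary, which adds steps.

**Alternative 3:** Cut both aryl–prenyl bonds (C8–CH2 and C5′–CH2) at once. Forward: twofold aromatic Claisen rearrangement of the 7,4′-bis(1,1-dimethylallyl) ether A5, prepared from (2S)-butin A6. This is attractive on step count. However, A5 requires base-mediated alkylation of O7 and O4′ in the presence of O3′ on a substrate whose C2 racemizes under base. The double thermal rearrangement would run on a molecule that already contains the labile stereocentre, and the C8/C6 choice would be made at the last stage on the most valuable intermediate. Taking C2 from A6 moves the stereochemical problem to the supply of a scarce starting material. The chosen plan uses the same sigmatropic logic early, on the achiral chromone 3.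

Key step: step 8

Assumption: the sense of induction of the pyridine-oxazoline ligand is taken from the facial model for cyclic enones, by which the (R)-ligand should place the aryl group on the Re face of C2 (giving 2S); if the sense proved opposite, the antipodal ligand would be used.

## Route

Step 1
Reactants: 1 7-hydroxy-4H-chromen-4-one
Product: 2 7-[(2-methylbut-3-yn-2-yl)oxy]-4H-chromen-4-one
Conditions: 3-chloro-3-methylbut-1-yne, K2CO3, KI, CuI (cat.), acetone, reflux
Reagents that add atoms: 3-chloro-3-methylbut-1-yne, CC(C)(Cl)C#C
Why: Copper-assisted propargylic etherification of the acidic 7-OH with a tertiary propargylic chloride, the standard entry to aryl 1,1-dimethylpropargyl ethers; anhydrous carbonate should not open the pyranone ring.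

Step 2
Reactants: 2 7-[(2-methylbut-3-yn-2-yl)oxy]-4H-chromen-4-one
Product: 3 7-[(2-methylbut-3-en-2-yl)oxy]-4H-chromen-4-one
Conditions: H2 (1 atm), Pd/CaCO3 poisoned with Pb(OAc)2 (Lindlar catalyst), quinoline, EtOAc, 23 °C
Reagents that add atoms: none
Why: Lindlar semi-hydrogenation of a terminal alkyne should stop at the vinyl group; the vinylogous-ester C2=C3 bond of the chromone is not expected to be reduced on the poisoned catalyst.

Step 3
Reactants: 3 7-[(2-methylbut-3-en-2-yl)oxy]-4H-chromen-4-one
Product: 4 7-hydroxy-8-(3-methylbut-2-en-1-yl)-4H-chromen-4-one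
Conditions: PhNEt2, 150 °C, argon
Reagents that add atoms: none
Why: Aromatic Claisen rearrangement; the [3,3] shift of the tertiary allyl ether transposes the allyl unit so that a normal prenyl group arrives at the ortho carbon, and tautomerization restores the phenol. C8 should be preferred over C6 because the C7–C8 bond of the benzopyranone has the higher double-bond character, as in 2-naphthyl allyl ethers.

Step 4
Reactants: 4 7-hydroxy-8-(3-methylbut-2-en-1-yl)-4H-chromen-4-one
Product: 5 7-(methoxymethoxy)-8-(3-methylbut-2-en-1-yl)-4H-chromen-4-one
Conditions: MOMCl, i-Pr2NEt, CH2Cl2, 0 to 23 °C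
Reagents that add atoms: chloromethyl methyl ether, COCCl
Why: Standard O-alkylation of a phenol to its methoxymethyl acetal with a hindered amine base, which should not attack C2 of the chromone.

Step 5
Reactants: 6 benzene-1,2-diol (catechol)
Product: 7 1,2-bis(methoxymethoxy)benzene
Conditions: MOMCl, i-Pr2NEt, CH2Cl2, 0 to 40 °C
Reagents that add atoms: chloromethyl methyl ether, COCCl
Why: Twofold acetal protection of a symmetric diol; no differentiation of the two oxygens is needed.

Step 6
Reactants: 7 1,2-bis(methoxymethoxy)benzene
Product: 10 1,2-bis(methoxymethoxy)-3-(3-methylbut-2-en-1-yl)benzene, via [2,3-bis(methoxymethoxy)phenyl]lithium 8 (not isolated), via [2,3-bis(methoxymethoxy)phenyl]copper 9 (not isolated)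
Conditions: n-BuLi, TMEDA, THF, 0 °C; CuI, −40 °C; prenyl bromide, −40 to 23 °C
Reagents that add atoms: 1-bromo-3-methylbut-2-ene, CC(C)=CCBr; n-butyllithium, [Li]CCCC (lithium of 8 only); CuI, [Cu]I (copper of 9 only)
Why: Directed ortho-metalation; the acetal oxygen directs lithiation to the adjacent ring carbon (the two ortho sites of 7 are equivalent). Transmetalation to the arylcopper species should favour substitution at the primary carbon of prenyl bromide over Wurtz-type side reactions.

Step 7
Reactants: 10 1,2-bis(methoxymethoxy)-3-(3-methylbut-2-en-1-yl)benzene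
Product: 12 [3,4-bis(methoxymethoxy)-5-(3-methylbut-2-en-1-yl)phenyl]boronic acid, via pinacol boronate 11 (not isolated)
Conditions: [Ir(OMe)(cod)]2 (cat.), 4,4′-di-tert-butyl-2,2′-bipyridine (cat.), B2pin2 (0.6 equiv), THF, 60 °C; then NaIO4, NH4OAc, acetone/H2O, 23 °C
Reagents that add atoms: bis(pinacolato)diboron, CC1(C)OB(OC1(C)C)B1OC(C)(C)C(C)(C)O1; water, O
Why: Iridium-catalysed aromatic C–H borylation is governed by sterics, and C5 of 10 is the only C–H without an ortho substituent; a trisubstituted alkene is a poor partner for the iridium boryl species. Buffered periodate cleavage of the pinacol unit then frees the boronic acid without acid that would endanger the acetals.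

Step 8
Reactants: 5 7-(methoxymethoxy)-8-(3-methylbut-2-en-1-yl)-4H-chromen-4-one; 12 [3,4-bis(methoxymethoxy)-5-(3-methylbut-2-en-1-yl)phenyl]boronic acid (2 equiv)
Product: 13 (2S)-2-[3,4-bis(methoxymethoxy)-5-(3-methylbut-2-en-1-yl)phenyl]-7-(methoxymethoxy)-8-(3-methylbut-2-en-1-yl)-2,3-dihydro-4H-chromen-4-one
Conditions: Pd(OCOCF3)2 (5 mol %), (R)-4-tert-butyl-2-(pyridin-2-yl)-4,5-dihydrooxazole [(R)-t-BuPyOx] (6 mol %), NH4PF6 (30 mol %), H2O (5 equiv), ClCH2CH2Cl, 60 °C
Reagents that add atoms: none
Why: Enantioselective conjugate addition of an arylboronic acid to a chromone under divalent palladium/pyridine-oxazoline catalysis, a known reaction type for chromones. Transmetalation of 12 to the cationic ligand-bound palladium centre gives an aryl–palladium species (palladium stays divalent throughout); the C2=C3 bond of 5 coordinates and inserts, the aryl group migrating to C2 and palladium to C3, and the resulting palladium enolate is protonated by water, releasing 13 and regenerating the catalyst. No ring is closed: ring C is already present and is only saturated at C2–C3. The single new stereocentre C2 is set under catalyst control in the insertion step, where the tert-butyl group of the (R)-ligand should block one enantiotopic face so that the aryl group is delivered to the Re face of C2, which corresponds to 2S. The step needs chemoselectivity for the electron-poor, cis-disubstituted C2=C3 bond over the two trisubstituted prenyl alkenes; the far faster insertion of a coordinating enone should secure this, and the meta-placed prenyl group of the aryl–palladium species cannot reach the metal for an intramolecular insertion. It also needs protonation of the enolate in preference to β-aryloxide elimination, which the base-free, water-containing medium should secure, so that no chalcone forms and C2 cannot racemize. Finally, transmetalation must outrun protodeboronation of the electron-rich 12, which is addressed by using 12 in excess.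

Step 9
Reactants: 13 (2S)-2-[3,4-bis(methoxymethoxy)-5-(3-methylbut-2-en-1-yl)phenyl]-7-(methoxymethoxy)-8-(3-methylbut-2-en-1-yl)-2,3-dihydro-4H-chromen-4-one
Product: 14 (2S)-2-[3,4-dihydroxy-5-(3-methylbut-2-en-1-yl)phenyl]-7-hydroxy-8-(3-methylbut-2-en-1-yl)-2,3-dihydro-4H-chromen-4-one
Conditions: HCl (3 M aq), MeOH, 40 °C, argon, monitored closely
Reagents that add atoms: none
Why: Acid-catalysed solvolysis of aryl methoxymethyl acetals, which should proceed at an acid strength and temperature below those needed to protonate the trisubstituted alkenes; the medium is non-basic, so C2 should keep its configuration.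

## Compound list

1 | 7-hydroxy-4H-chromen-4-one | O=c1ccoc2cc(O)ccc12 | starting material
2 | 7-[(2-methylbut-3-yn-2-yl)oxy]-4H-chromen-4-one | O=c1ccoc2cc(OC(C)(C)C#C)ccc12 | intermediate
3 | 7-[(2-methylbut-3-en-2-yl)oxy]-4H-chromen-4-one | O=c1ccoc2cc(OC(C)(C)C=C)ccc12 | intermediate
4 | 7-hydroxy-8-(3-methylbut-2-en-1-yl)-4H-chromen-4-one | O=c1ccoc2c(CC=C(C)C)c(O)ccc12 | intermediate
5 | 7-(methoxymethoxy)-8-(3-methylbut-2-en-1-yl)-4H-chromen-4-one | O=c1ccoc2c(CC=C(C)C)c(OCOC)ccc12 | intermediate
6 | benzene-1,2-diol (catechol) | Oc1ccccc1O | starting material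
7 | 1,2-bis(methoxymethoxy)benzene | COCOc1ccccc1OCOC | intermediate
8 | [2,3-bis(methoxymethoxy)phenyl]lithium | [Li]c1cccc(OCOC)c1OCOC | intermediate
9 | [2,3-bis(methoxymethoxy)phenyl]copper | [Cu]c1cccc(OCOC)c1OCOC | intermediate
10 | 1,2-bis(methoxymethoxy)-3-(3-methylbut-2-en-1-yl)benzene | COCOc1cccc(CC=C(C)C)c1OCOC | intermediate
11 | 2-[3,4-bis(methoxymethoxy)-5-(3-methylbut-2-en-1-yl)phenyl]-4,4,5,5-tetramethyl-1,3,2-dioxaborolane | COCOc1cc(B2OC(C)(C)C(C)(C)O2)cc(CC=C(C)C)c1OCOC | intermediate
12 | [3,4-bis(methoxymethoxy)-5-(3-methylbut-2-en-1-yl)phenyl]boronic acid | COCOc1cc(B(O)O)cc(CC=C(C)C)c1OCOC | intermediate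
13 | (2S)-2-[3,4-bis(methoxymethoxy)-5-(3-methylbut-2-en-1-yl)phenyl]-7-(methoxymethoxy)-8-(3-methylbut-2-en-1-yl)-2,3-dihydro-4H-chromen-4-one | CC(C)=CCc1cc([C@@H]2CC(=O)c3ccc(OCOC)c(CC=C(C)C)c3O2)cc(OCOC)c1OCOC | intermediate
14 | (2S)-2-[3,4-dihydroxy-5-(3-methylbut-2-en-1-yl)phenyl]-7-hydroxy-8-(3-methylbut-2-en-1-yl)-2,3-dihydro-4H-chromen-4-one | CC(C)=CCc1cc([C@@H]2CC(=O)c3ccc(O)c(CC=C(C)C)c3O2)cc(O)c1O | target

## Step count and least certain steps

Total: 9 steps. Longest linear sequence: 6 steps (steps 1, 2, 3, 4, 8, 9); the ring B branch (steps 5, 6, 7) joins at step 8.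

**Step 8 (key step).** The 7-alkoxy group makes the chromone electron-rich, so insertion may be slow and protodeboronation of the electron-rich 12 may consume the nucleophile first; facial discrimination may also be insufficient. Fallback (resolution in place of asymmetric C–C bond formation; sets out from 5 and 12, returns at 13): 5 and 12 are joined without stereocontrol through a more nucleophilic aryl species of monovalent rhodium ([Rh(OH)(cod)]2, dioxane/H2O, 50 °C) to give the racemic tris(methoxymethyl) flavanone F1. Kinetic resolution by asymmetric transfer hydrogenation (RuCl[(R,R)-TsDPEN](p-cymene), a complex of divalent ruthenium, HCO2H/Et3N, EtOAc, 23 °C, stopped near half conversion) should reduce the (2R)-ketone to the (2R,4R)-cis-flavan-4-ol F2 and leave (2S)-13, separated by chromatography. The (R,R)-complex is chosen by analogy with the sense of reduction of aryl alkyl ketones.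

**Step 7.** Iridium-catalysed hydroboration or vinylic borylation of the prenyl alkene may compete with aromatic borylation, and cleavage of the pinacol ester may be incomplete. Fallback (alkene introduced after the borylation; sets out from 7, returns at 11): ortho-lithiation of 7 (n-BuLi, THF, 0 °C, through 8) and quenching with I2 gives 1-iodo-2,3-bis(methoxymethoxy)benzene F3. Steric C–H borylation ([Ir(OMe)(cod)]2, 4,4′-di-tert-butyl-2,2′-bipyridine, B2pin2) at the only unhindered position gives the iodo pinacol boronate F4. Base-free Stille coupling with tributyl(3-methylbut-2-en-1-yl)stannane (Pd(PPh3)4, DMF, 80 °C), under which the boronate should not transmetalate, gives 11, which is cleaved to 12 as in the second stage of step 7.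

**Step 3.** Part of the material may rearrange to C6, the tertiary allyl group may be lost thermally as isoprene, and the o-prenylphenol may cyclize at high temperature. Fallback (cross-coupling in place of the sigmatropic shift; sets out from 1, returns at 5): electrophilic iodination of 1 (NIS, MeCN, 23 °C) at C8, the position between O1 and O7, gives 7-hydroxy-8-iodo-4H-chromen-4-one F5. Protection (MOMCl, i-Pr2NEt, CH2Cl2) gives 8-iodo-7-(methoxymethoxy)-4H-chromen-4-one F6, and Stille coupling with tributyl(3-methylbut-2-en-1-yl)stannane (Pd(PPh3)4, DMF, 90 °C) gives 5.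

**Step 9.** Acid-promoted addition of the liberated phenols to the neighbouring prenyl alkenes (chroman formation) may compete with cleavage of three acetals, and prolonged acid may open ring C at C2. Fallback (fluoride-labile silyl ethers in place of acetals; sets out from 4 and 6, returns at 14):
- Ring A: 4 is silylated (TBSCl, imidazole, DMF) to the 7-silyloxy chromone F7.
- Ring B: 6, used in excess, is monoalkylated (3-chloro-3-methylbut-1-yne, K2CO3, KI, CuI cat., acetone) to the propargyl ether F8, semi-hydrogenated (H2, Lindlar catalyst as in step 2) to the allyl ether F9, and rearranged (PhNEt2, 130 °C) to 3-prenylcatechol F10. Bis-silylation (TBSCl, imidazole, DMF) gives the bis(silyl) ether F11. The one-pot borylation/periodate cleavage of step 7 gives, through the pinacol boronate F12, the boronic acid F13.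
- Union and release: F7 and F13 are joined under the conditions of step 8 to the (2S)-tris(silyl) flavanone F14, and Et3N·3HF (THF, 23 °C) releases 14 under non-basic, only weakly acidic conditions.

## Further compounds

F1 | step 8 | rac-2-[3,4-bis(methoxymethoxy)-5-(3-methylbut-2-en-1-yl)phenyl]-7-(methoxymethoxy)-8-(3-methylbut-2-en-1-yl)-2,3-dihydro-4H-chromen-4-one | CC(C)=CCc1cc(C2CC(=O)c3ccc(OCOC)c(CC=C(C)C)c3O2)cc(OCOC)c1OCOC
F2 | step 8 | (2R,4R)-2-[3,4-bis(methoxymethoxy)-5-(3-methylbut-2-en-1-yl)phenyl]-7-(methoxymethoxy)-8-(3-methylbut-2-en-1-yl)-3,4-dihydro-2H-chromen-4-ol | CC(C)=CCc1cc([C@H]2C[C@@H](O)c3ccc(OCOC)c(CC=C(C)C)c3O2)cc(OCOC)c1OCOC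
F3 | step 7 | 1-iodo-2,3-bis(methoxymethoxy)benzene | COCOc1cccc(I)c1OCOC
F4 | step 7 | 2-[3-iodo-4,5-bis(methoxymethoxy)phenyl]-4,4,5,5-tetramethyl-1,3,2-dioxaborolane | COCOc1cc(B2OC(C)(C)C(C)(C)O2)cc(I)c1OCOC
F5 | step 3 | 7-hydroxy-8-iodo-4H-chromen-4-one | O=c1ccoc2c(I)c(O)ccc12
F6 | step 3 | 8-iodo-7-(methoxymethoxy)-4H-chromen-4-one | O=c1ccoc2c(I)c(OCOC)ccc12
F7 | step 9 | 7-[(tert-butyldimethylsilyl)oxy]-8-(3-methylbut-2-en-1-yl)-4H-chromen-4-one | O=c1ccoc2c(CC=C(C)C)c(O[Si](C)(C)C(C)(C)C)ccc12
F8 | step 9 | 2-[(2-methylbut-3-yn-2-yl)oxy]phenol | C#CC(C)(C)Oc1ccccc1O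
F9 | step 9 | 2-[(2-methylbut-3-en-2-yl)oxy]phenol | C=CC(C)(C)Oc1ccccc1O
F10 | step 9 | 3-(3-methylbut-2-en-1-yl)benzene-1,2-diol | CC(C)=CCc1cccc(O)c1O
F11 | step 9 | 1,2-bis[(tert-butyldimethylsilyl)oxy]-3-(3-methylbut-2-en-1-yl)benzene | CC(C)=CCc1cccc(O[Si](C)(C)C(C)(C)C)c1O[Si](C)(C)C(C)(C)C
F12 | step 9 | 2-{3,4-bis[(tert-butyldimethylsilyl)oxy]-5-(3-methylbut-2-en-1-yl)phenyl}-4,4,5,5-tetramethyl-1,3,2-dioxaborolane | CC(C)=CCc1cc(B2OC(C)(C)C(C)(C)O2)cc(O[Si](C)(C)C(C)(C)C)c1O[Si](C)(C)C(C)(C)C
F13 | step 9 | {3,4-bis[(tert-butyldimethylsilyl)oxy]-5-(3-methylbut-2-en-1-yl)phenyl}boronic acid | CC(C)=CCc1cc(B(O)O)cc(O[Si](C)(C)C(C)(C)C)c1O[Si](C)(C)C(C)(C)C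
F14 | step 9 | (2S)-2-{3,4-bis[(tert-butyldimethylsilyl)oxy]-5-(3-methylbut-2-en-1-yl)phenyl}-7-[(tert-butyldimethylsilyl)oxy]-8-(3-methylbut-2-en-1-yl)-2,3-dihydro-4H-chromen-4-one | CC(C)=CCc1cc([C@@H]2CC(=O)c3ccc(O[Si](C)(C)C(C)(C)C)c(CC=C(C)C)c3O2)cc(O[Si](C)(C)C(C)(C)C)c1O[Si](C)(C)C(C)(C)C
A1 | alternative 1 | (E)-3-[3,4-bis(methoxymethoxy)-5-(3-methylbut-2-en-1-yl)phenyl]-1-[2-hydroxy-4-(methoxymethoxy)-3-(3-methylbut-2-en-1-yl)phenyl]prop-2-en-1-one | COCOc1ccc(C(=O)/C=C/c2cc(CC=C(C)C)c(OCOC)c(OCOC)c2)c(O)c1CC=C(C)C
A2 | alternative 1 | 1-[2-hydroxy-4-(methoxymethoxy)-3-(3-methylbut-2-en-1-yl)phenyl]ethan-1-one | CC(=O)c1ccc(OCOC)c(CC=C(C)C)c1O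
A3 | alternative 1 | 3,4-bis(methoxymethoxy)-5-(3-methylbut-2-en-1-yl)benzaldehyde | COCOc1cc(C=O)cc(CC=C(C)C)c1OCOC
A4 | alternative 2 | (3R)-3-[3,4-bis(methoxymethoxy)-5-(3-methylbut-2-en-1-yl)phenyl]-3-hydroxy-1-[2-hydroxy-4-(methoxymethoxy)-3-(3-methylbut-2-en-1-yl)phenyl]propan-1-one | COCOc1ccc(C(=O)C[C@@H](O)c2cc(CC=C(C)C)c(OCOC)c(OCOC)c2)c(O)c1CC=C(C)C
A5 | alternative 3 | (2S)-2-{3-hydroxy-4-[(2-methylbut-3-en-2-yl)oxy]phenyl}-7-[(2-methylbut-3-en-2-yl)oxy]-2,3-dihydro-4H-chromen-4-one | C=CC(C)(C)Oc1ccc([C@@H]2CC(=O)c3ccc(OC(C)(C)C=C)cc3O2)cc1O
A6 | alternative 3 | (2S)-2-(3,4-dihydroxyphenyl)-7-hydroxy-2,3-dihydro-4H-chromen-4-one ((2S)-butin) | O=C1C[C@@H](c2ccc(O)c(O)c2)Oc2cc(O)ccc12
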